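Readings and results were computed with made-up constants, noise included.

Whatever the time, substrate, single product, double product and tris adduct together hold the substrate charged, so I mark each flask by a, the fraction of substrate left, and ask how the rest divides.

| flask | substrate | coupling partner | scavenger | remark | time |
|---|---|---|---|---|---|
| epsilon | 0.028 M | 0.036 M | 6 mM | run made earlier |  |
| eta | 0.044 M | 0.036 M | 6 mM | run made earlier |  |
| maple | 0.020 M | 0.0360 M | 6.00 mM |  | 5.0 min |
| alder | 0.020 M | 0.0360 M | 6.00 mM |  | 4.0 min |
| birch | 0.020 M | 0.0360 M | 6.00 mM |  | 3.0 min |

| run | time / min | substrate / % | double product / % | tris adduct / % | single product / % |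
|---|---|---|---|---|---|
| epsilon | 0.333 | 68.4 | 3.6 | 0 | 26.7 |
| epsilon | 0.833 | 47.9 | 12.3 | 0 | 38.1 |
| epsilon | 1.50 | 33.5 | 22.2 | 1.5 | 41.8 |
| epsilon | 2.50 | 25.7 | 30.3 | 0 | 43.4 |
| eta | 0.200 | 81.1 | 1.0 | 0 | 18.7 |
| eta | 0.417 | 68.5 | 3.4 | 2.6 | 26.7 |
| eta | 1.00 | 52.2 | 11.7 | 0 | 37.3 |
| eta | 2.50 | 38.6 | 17.4 | 0 | 41.2 |

(each reading ± 1 percentage point)

- which of these there is most of at the end, counted by the substrate in it, maple (single product / double product / tris adduct / substrate)
- which of these there is most of at the end, counted by the substrate in it, alder (single product / double product / tris adduct / substrate)
- which of these there is most of at the end, counted by the substrate in it, birch (single product / double product / tris adduct / substrate)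
- final amount of the leader among these, as a percentage of the substrate charged, in maple
- final amount of the leader among these, as a percentage of the substrate charged, in alder
- final amount of the leader among these, as a percentage of the substrate charged, in birch

I follow one molecule of coupling partner to its fork: it lands on a substrate or on a single product. As I read the runs, both additions draw on the same free partner, so partner and clock cancel from the ratio. I read the per-molecule preference for single product, the selectivity factor s, as double gained over substrate lost, times mean substrate over mean single. Epsilon from 0.833 min to 2.50 min gives 0.732, eta from 0.417 min to 2.50 min gives 0.739, and I carry s = 0.735. Integrated, the single-product fraction is (a^s − a)/(1 − s), and double plus tris is the remainder.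

Epsilon reached 25.7% substrate in 2.50 min. At that pace birch reaches 19.6% in 3.0 min, and birch charges less substrate than epsilon, so each percent converted costs less partner and its a should lie lower. There the rule puts single product at 39.9% and double plus tris at 40.5%, about level. With a lower than that, I expect double product to lead in birch, and alder and maple run longer.

The forecast names double product for maple, alder and birch, at 58%, 53% and 46%: “the steps look like sequential additions”. Its birch figure stands above my level point.

The flasks give double product in each, at 56.5%, 51.8% and 45.0%.

    coupling partner + single product → double product + released group (k = 0.430 /M/s)
    substrate + coupling partner → single product + released group (k = 0.620 /M/s)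
    scavenger + released group → scavenged by-product (k = 84.0 /M/s)
    coupling partner + released group ⇌ idle adduct, settled at all times (K = 46.0 /M)
    coupling partner + double product → tris adduct + released group (k = 0.0270 /M/s)
    released group → by-product carried off (k = 0.0920 /s)

So the forecast holds. In alder at the end, double product is made 10.7 times faster than it is used up, each step taken net. Alder's substrate of 11.1% put into the rule gives 33.1% single product, against 34.8% in the flask.

A neighbouring flask, alder with 0.0080 M substrate, ends with 2.29% of it. For that neighbour the rule gives 14.9% single product and 82.8% double plus tris. The neighbouring flask holds 16.3% single product and 81.4% double plus tris.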